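## Retrosynthetic overview

- Ring A (the benzoate ring, made first) is cut to methyl 3-(4-hydroxyphenyl)propanoate 1 and methyl 3,5-dioxohexanoate 2. Claisen acylation gives triketo ester 3 and aldol aromatisation gives resorcylate 4. Ring C (the 4-hydroxyphenyl ring) comes in with 1 and stays unprotected.
- The C-3 prenyl group is cut at the aryl–CH2 bond to 4 and prenyl bromide 5, giving 6.
- Ring B (the pyran ring, made last) is cut at the O–C(CH3)2 bond. 2-Methylbut-1-en-3-yne 7 is joined to O-4 of 6 as ether 8 (the key C–O bond). A Claisen shift (allenylphenol 9), a 1,5-H shift (quinone methide 10) and an oxa-6π closure then re-form that C–O bond inside the ring of target 11.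

Assumption: the target has no stereocentre and its only ring alkene is necessarily cis, so it is achiral and no stereocontrol is needed.

## Route

Step 1
Reactants: 1 methyl 3-(4-hydroxyphenyl)propanoate; 2 methyl 3,5-dioxohexanoate
Product: 4 methyl 2,4-dihydroxy-6-[2-(4-hydroxyphenyl)ethyl]benzoate, via triketo ester 3 (not isolated)
Conditions: 2 (2 equiv), LiN(iPr)2 (7 equiv), THF, 0 °C; add 1, 0 °C → rt; then aq. K2CO3/KHCO3 (pH 9.5), MeOH, rt; 1 M HCl
Reagents that add atoms: none
Why: Biomimetic polyketide sequence (Harris-type Claisen acylation, then intramolecular aldol condensation and aromatisation): the terminal C-6 carbanion of the trianion of 2 is its most nucleophilic site and is acylated by ester 1 (whose lithium phenoxide is inert), and at pH about 9.5 the doubly activated C-2 methylene of 3 adds to the C-7 ketone and the ring aromatises by loss of water, which places the ester between the 2-OH and the arylethyl chain; no stereocentre is formed.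

Step 2
Reactants: 4 methyl 2,4-dihydroxy-6-[2-(4-hydroxyphenyl)ethyl]benzoate; 5 1-bromo-3-methylbut-2-ene (prenyl bromide)
Product: 6 methyl 2,4-dihydroxy-6-[2-(4-hydroxyphenyl)ethyl]-3-(3-methylbut-2-en-1-yl)benzoate
Conditions: NaH (1.05 equiv), toluene, 0 °C → rt; then 5 (1.1 equiv), rt → 60 °C
Reagents that add atoms: none
Why: ortho C-alkylation of a sodium phenoxide in a non-polar solvent (SN2 on the allylic bromide, tight ion pair favouring C- over O-attack): one equivalent of NaH ionises only the most acidic 4-OH (para to the ester), and the ring attacks 5 from C-3, the most electron-rich carbon between the two oxygens, not from the hindered C-5 or the un-ionised ring C phenol; no stereocentre is formed.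

Step 3
Reactants: 6 methyl 2,4-dihydroxy-6-[2-(4-hydroxyphenyl)ethyl]-3-(3-methylbut-2-en-1-yl)benzoate; 7 2-methylbut-1-en-3-yne
Product: 11 methyl 7-hydroxy-5-[2-(4-hydroxyphenyl)ethyl]-2,2-dimethyl-8-(3-methylbut-2-en-1-yl)-2H-chromene-6-carboxylate, via aryl propargyl ether 8 (not isolated), via allenylphenol 9 (not isolated), via vinyl quinone methide 10 (not isolated)
Conditions: [Cu(MeCN)4]PF6 (5 mol %), iPr2NEt (20 mol %), 7 (5 equiv), MeCN, sealed tube, 40 °C; then 140 °C
Reagents that add atoms: none
Why: Proposed new method: copper-catalysed Markovnikov hydro-aryloxylation of a 1,3-enyne, in which monovalent copper and iPr2NEt turn 7 into a copper enynyl acetylide, iPr2NEtH+ protonates its terminal CH2 (δ-carbon) to give the same copper allenylidene/tertiary propargyl cation that propargylic carbonates give by loss of a leaving group (the microscopic reverse of the enyne-forming elimination seen as a side path in those substitutions, and analogous to the established δ-protonation of ruthenium enynyl complexes to allenylidenes), the amine-paired 4-phenoxide (only the 4-OH is acidic enough, the chelated 2-OH and the ring C phenol are not) attacks the γ-carbon to make the O–C(CH3)2 bond of 8 and protonolysis frees the catalyst, after which heating drives the known aryl propargyl ether Claisen rearrangement to C-5 (C-3 is blocked) giving 9, a 1,5-H shift to the Z-configured 10 and oxa-6π electrocyclisation to the 2,2-dimethyl-2H-chromene, this irreversible cascade also draining the reversible addition; closest known reaction type: copper-catalysed propargylic etherification of phenols with 2-methylbut-3-yn-2-yl carbonates or trifluoroacetates followed by thermal chromene formation; no stereocentre is formed.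

## Compound list

1 | methyl 3-(4-hydroxyphenyl)propanoate | COC(=O)CCc1ccc(O)cc1 | starting material
2 | methyl 3,5-dioxohexanoate | COC(=O)CC(=O)CC(C)=O | starting material
3 | methyl 9-(4-hydroxyphenyl)-3,5,7-trioxononanoate (triketo tautomer drawn) | COC(=O)CC(=O)CC(=O)CC(=O)CCc1ccc(O)cc1 | intermediate
4 | methyl 2,4-dihydroxy-6-[2-(4-hydroxyphenyl)ethyl]benzoate | COC(=O)c1c(O)cc(O)cc1CCc1ccc(O)cc1 | intermediate
5 | 1-bromo-3-methylbut-2-ene | CC(C)=CCBr | starting material
6 | methyl 2,4-dihydroxy-6-[2-(4-hydroxyphenyl)ethyl]-3-(3-methylbut-2-en-1-yl)benzoate | COC(=O)c1c(O)c(CC=C(C)C)c(O)cc1CCc1ccc(O)cc1 | intermediate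
7 | 2-methylbut-1-en-3-yne | CC(=C)C#C | starting material
8 | methyl 2-hydroxy-6-[2-(4-hydroxyphenyl)ethyl]-3-(3-methylbut-2-en-1-yl)-4-[(2-methylbut-3-yn-2-yl)oxy]benzoate | COC(=O)c1c(O)c(CC=C(C)C)c(OC(C)(C)C#C)cc1CCc1ccc(O)cc1 | intermediate
9 | methyl 2,4-dihydroxy-6-[2-(4-hydroxyphenyl)ethyl]-3-(3-methylbut-2-en-1-yl)-5-(3-methylbuta-1,2-dien-1-yl)benzoate | COC(=O)c1c(O)c(CC=C(C)C)c(O)c(C=C=C(C)C)c1CCc1ccc(O)cc1 | intermediate
10 | methyl (5Z)-2-hydroxy-6-[2-(4-hydroxyphenyl)ethyl]-3-(3-methylbut-2-en-1-yl)-5-(3-methylbut-2-en-1-ylidene)-4-oxocyclohexa-1(6),2-diene-1-carboxylate | COC(=O)C1=C(CCc2ccc(O)cc2)/C(=C/C=C(C)C)C(=O)C(CC=C(C)C)=C1O | intermediate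
11 | methyl 7-hydroxy-5-[2-(4-hydroxyphenyl)ethyl]-2,2-dimethyl-8-(3-methylbut-2-en-1-yl)-2H-chromene-6-carboxylate (CNP0133674.0, achiral) | COC(=O)c1c(O)c(CC=C(C)C)c2c(c1CCc1ccc(O)cc1)C=CC(C)(C)O2 | target

## Step count and risks

Total step count: 3. Longest linear sequence: 3 steps (1 and 2 → 4 → 6 → 11).

Steps most likely to fail, in order:

Step 3, the new copper step. The O–H addition may lie on the wrong side of equilibrium, the enyne may oligomerise on copper, or the cation may be attacked by carbon and not by oxygen. The fallback is known chemistry and runs from 6 to 11. It is a formal [3+3] chromene annulation with 3-methylbut-2-enal (ethylenediammonium diacetate 20 mol %, xylene, 140 °C). A Knoevenagel-type C–C bond at C-5 is made first, loss of water gives quinone methide 10 from the other side, and 10 closes by the same oxa-6π step. It makes no compound outside the list (entry F0).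

Step 2, direct C-prenylation. O-prenylation, attack at C-5 and double alkylation compete, so the yield is expected to be moderate. The fallback runs from 4 to 6 and brings the prenyl group in through oxygen. Zerovalent-palladium-catalysed O-alkylation of the 4-OH with tert-butyl 2-methylbut-3-en-2-yl carbonate (Pd(PPh3)4 5 mol %, THF, 0 °C) gives the 1,1-dimethylallyl ether methyl 2-hydroxy-6-[2-(4-hydroxyphenyl)ethyl]-4-[(2-methylbut-3-en-2-yl)oxy]benzoate F1. After filtration through silica, aromatic Claisen rearrangement (toluene, 110 °C) moves the allyl unit with allylic inversion to C-3, the position favoured by the chelated salicylate, and gives 6.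

Step 1, acylation of the trianion by an enolisable ester. Proton transfer from 1 and other cyclisation modes of 3 (pyrone or acylphloroglucinol) can lower the yield. The fallback runs from 1 to 4 and builds ring A by Michael addition and Claisen closure instead. Reduction of 1 with iBu2AlH (2.2 equiv, CH2Cl2, −78 °C) gives 3-(4-hydroxyphenyl)propanal F2. Wittig olefination with Ph3P=CHC(O)CH3 (toluene, 80 °C) gives (E)-6-(4-hydroxyphenyl)hex-3-en-2-one F3. Dimethyl malonate with NaOMe in refluxing MeOH gives racemic trans-methyl 2-hydroxy-6-[2-(4-hydroxyphenyl)ethyl]-4-oxocyclohex-2-ene-1-carboxylate F4. Bromination and dehydrobromination (Br2 1.0 equiv, DMF, 0 → 80 °C; the enolised 1,3-dione reacts far faster than the phenol ring) aromatise F4 to 4.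

## Further compounds

F0 | step 3 | none | none
F1 | step 2 | methyl 2-hydroxy-6-[2-(4-hydroxyphenyl)ethyl]-4-[(2-methylbut-3-en-2-yl)oxy]benzoate | COC(=O)c1c(O)cc(OC(C)(C)C=C)cc1CCc1ccc(O)cc1
F2 | step 1 | 3-(4-hydroxyphenyl)propanal | O=CCCc1ccc(O)cc1
F3 | step 1 | (E)-6-(4-hydroxyphenyl)hex-3-en-2-one | CC(=O)/C=C/CCc1ccc(O)cc1
F4 | step 1 | racemic trans-methyl 2-hydroxy-6-[2-(4-hydroxyphenyl)ethyl]-4-oxocyclohex-2-ene-1-carboxylate (one enantiomer drawn) | COC(=O)[C@@H]1[C@@H](CCc2ccc(O)cc2)CC(=O)C=C1O
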